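**Retrosynthetic overview**
1. The last operation frees the ring B catechol from two benzyl ethers and leaves the skeleton unchanged.
2. The key disconnections are two aryl C–O bonds on ring A: O1–C8a, which closes pyranone ring C, and C5–OMe. Both trace back to the two equivalent C–Br bonds of a 2,6-dibromo-3,4,5-trimethoxyphenyl 1,3-diketone.
3. That diketone comes from a crossed Claisen condensation of the dibromo acetophenone with methyl 3,4-bis(benzyloxy)benzoate. It is made in the same flask, with the same base and solvent.
4. The dibromo ketone comes from double ring bromination of 3',4',5'-trimethoxyacetophenone.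
5. Ring order: rings A and B are bought as benzene rings. Ring C is the only ring formed, in step 2.

Assumption: the target SMILES has no stereocentre and no stereogenic double bond, so the compound is achiral and no stereocontrol is needed.

Step 1
Reactants: 1 1-(3,4,5-trimethoxyphenyl)ethan-1-one (3',4',5'-trimethoxyacetophenone)
Product: 3 1-(2,6-dibromo-3,4,5-trimethoxyphenyl)ethan-1-one, via monobromo ketone 2 (not isolated)
Conditions: NBS (2.3 equiv), MeCN, dark, rt, 2 h, then 60 °C, 6 h
Reagents that add atoms: N-bromosuccinimide O=C1CCC(=O)N1Br
Why: Electrophilic aromatic bromination (SEAr): in polar MeCN without acid or light, NBS attacks the only two free ring positions (each ortho to one methoxy group and para to another) faster than the ketone enolises, and once the first bromine has twisted the acetyl group out of conjugation its deactivating effect fades, so the second equivalent position follows on warming; no stereocentre is formed.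

Step 2
Reactants: 3 1-(2,6-dibromo-3,4,5-trimethoxyphenyl)ethan-1-one; 4 methyl 3,4-bis(benzyloxy)benzoate
Product: 7 2-[3,4-bis(benzyloxy)phenyl]-5,6,7,8-tetramethoxy-4H-chromen-4-one, via dibromo diketone 5 (not isolated), via 5-bromoflavone 6 (not isolated)
Conditions: one pot: dry NaOMe (5 equiv), DMF, N2, 70 °C, 3 h; then CuBr (20 mol %), 110 °C, 10 h; cold dilute aq HCl work-up
Reagents that add atoms: sodium methoxide [Na+].[O-]C
Why: Proposed new method: NaOMe first drives a routine crossed Claisen condensation (the carbonyl of 3 is shielded by two ortho bromines and cannot self-condense, and 4 has no alpha hydrogen) to the sodium enolate of 5; this beta-diketonate is itself a good ligand for monovalent copper and holds it next to the two equivalent ortho C–Br bonds, so oxidative addition and C–O reductive elimination from trivalent copper close ring C (O1–C8a) to give 6, whose remaining bromide, now peri to the copper-binding C4 carbonyl, is exchanged by methoxide (C5–OMe); C-arylation would need a four-membered ring, and every order of events (cyclise then methoxylate, or methoxylate then cyclise) ends at the same product 7, so no regiochemical issue arises; the closest known reaction types are the intramolecular Ullmann-type O-arylation of 1-(2-haloaryl)-1,3-diketones to chromones and the CuBr/NaOMe methoxylation of hindered electron-rich aryl bromides, which have not been merged into one desymmetrising double C–O coupling on a 2,6-dibromoaryl diketone; no stereocentre is formed.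

Step 3
Reactants: 7 2-[3,4-bis(benzyloxy)phenyl]-5,6,7,8-tetramethoxy-4H-chromen-4-one
Product: 8 2-(3,4-dihydroxyphenyl)-5,6,7,8-tetramethoxy-4H-chromen-4-one (3',4'-dihydroxy-5,6,7,8-tetramethoxyflavone)
Conditions: H2 (1 atm), 10% Pd/C, THF–MeOH 1:1, rt, 5 h
Reagents that add atoms: none
Why: Catalytic hydrogenolysis of aryl benzyl ethers: the benzylic C–O bonds are cleaved on Pd at room temperature, the four aryl methyl ethers are inert, and the chromone C2=C3 bond is not reduced under such mild conditions; no stereocentre is formed.

**Compound list**
1 | 1-(3,4,5-trimethoxyphenyl)ethan-1-one | CC(=O)c1cc(OC)c(OC)c(OC)c1 | starting material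
2 | 1-(2-bromo-3,4,5-trimethoxyphenyl)ethan-1-one | CC(=O)c1cc(OC)c(OC)c(OC)c1Br | intermediate
3 | 1-(2,6-dibromo-3,4,5-trimethoxyphenyl)ethan-1-one | CC(=O)c1c(Br)c(OC)c(OC)c(OC)c1Br | intermediate
4 | methyl 3,4-bis(benzyloxy)benzoate | COC(=O)c1ccc(OCc2ccccc2)c(OCc2ccccc2)c1 | starting material
5 | 1-[3,4-bis(benzyloxy)phenyl]-3-(2,6-dibromo-3,4,5-trimethoxyphenyl)propane-1,3-dione | O=C(CC(=O)c1ccc(OCc2ccccc2)c(OCc2ccccc2)c1)c1c(Br)c(OC)c(OC)c(OC)c1Br | intermediate
6 | 2-[3,4-bis(benzyloxy)phenyl]-5-bromo-6,7,8-trimethoxy-4H-chromen-4-one | COc1c(OC)c(Br)c2c(=O)cc(-c3ccc(OCc4ccccc4)c(OCc4ccccc4)c3)oc2c1OC | intermediate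
7 | 2-[3,4-bis(benzyloxy)phenyl]-5,6,7,8-tetramethoxy-4H-chromen-4-one | COc1c(OC)c(OC)c2c(=O)cc(-c3ccc(OCc4ccccc4)c(OCc4ccccc4)c3)oc2c1OC | intermediate
8 | 2-(3,4-dihydroxyphenyl)-5,6,7,8-tetramethoxy-4H-chromen-4-one | COc1c(OC)c(OC)c2c(=O)cc(-c3ccc(O)c(O)c3)oc2c1OC | target

Total step count: 3. Longest linear sequence: 3.

**Steps most likely to fail**

(a) Step 2, the new cascade, carries the most risk.
- Copper and methoxide can reduce the C5–Br bond to C5–H.
- Hot methoxide can cleave the diketone by a retro-Claisen reaction.
- The electron-rich ester may condense slowly.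

The fallback uses only known chemistry and closes ring C through the other C–O bond. It sets out from 3. Standard CuBr/NaOMe methoxylation in DMF at 110 °C exchanges both bromines and gives 2',3',4',5',6'-pentamethoxyacetophenone F1. BCl3 (1.1 equiv, CH2Cl2, −20 °C) removes one of the two equivalent methyl ethers ortho to the chelating ketone and gives 2'-hydroxy-3',4',5',6'-tetramethoxyacetophenone F2. Claisen–Schmidt condensation with purchased 3,4-bis(benzyloxy)benzaldehyde (KOH, EtOH, rt) gives (E)-3,4-bis(benzyloxy)-2'-hydroxy-3',4',5',6'-tetramethoxychalcone F3. Iodine (10 mol %) in DMSO at 120 °C then forms O1–C2 by oxa-Michael addition and dehydrogenation. The fallback comes back to the route at 7.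

(b) Step 1 can go astray by bromination of the acetyl CH3 through the enol, or by a stalled second ring bromination. The fallback switches off enolisation by masking the ketone. It sets out from 1. Ethylene glycol with TsOH (cat.) in toluene under Dean–Stark conditions gives 2-methyl-2-(3,4,5-trimethoxyphenyl)-1,3-dioxolane F4. NBS (2.2 equiv) with solid NaHCO3 in MeCN brominates both free positions of the now more electron-rich ring and gives 2-(2,6-dibromo-3,4,5-trimethoxyphenyl)-2-methyl-1,3-dioxolane F5. Dilute aq HCl in acetone releases the ketone, and the fallback comes back to the route at 3.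

(c) Step 3 can suffer from catalyst poisoning by traces of copper or bromide carried over from step 2, or from partial saturation of C2=C3 to the flavanone. The fallback replaces metal-catalysed hydrogenolysis with metal-free acidolysis. It sets out from 7. TFA with pentamethylbenzene (6 equiv) as benzyl cation trap at 40 °C cleaves both benzyl ethers and leaves the methyl ethers untouched. It arrives directly at 8 and makes no new compound (entry F0).

**Further compounds**
F1 | step 2 | 2',3',4',5',6'-pentamethoxyacetophenone | CC(=O)c1c(OC)c(OC)c(OC)c(OC)c1OC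
F2 | step 2 | 2'-hydroxy-3',4',5',6'-tetramethoxyacetophenone | CC(=O)c1c(O)c(OC)c(OC)c(OC)c1OC
F3 | step 2 | (E)-3,4-bis(benzyloxy)-2'-hydroxy-3',4',5',6'-tetramethoxychalcone | COc1c(O)c(C(=O)/C=C/c2ccc(OCc3ccccc3)c(OCc3ccccc3)c2)c(OC)c(OC)c1OC
F4 | step 1 | 2-methyl-2-(3,4,5-trimethoxyphenyl)-1,3-dioxolane | CC1(OCCO1)c1cc(OC)c(OC)c(OC)c1
F5 | step 1 | 2-(2,6-dibromo-3,4,5-trimethoxyphenyl)-2-methyl-1,3-dioxolane | CC1(OCCO1)c1c(Br)c(OC)c(OC)c(OC)c1Br
F0 | step 3 | none | none
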